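5 questions stand on these flasks, and they hang on one count: how many half-lives of the polymerisation rate fit into each flask's time.

| setting | Wednesday's | Monday's | Thursday's | red | grey | violet | ochre |
|---|---|---|---|---|---|---|---|
| free monomer | 0.053 M | 0.053 M | 0.026 M | 0.053 M | 0.053 M | 0.053 M | 0.053 M |
| initiator | 0.17 mM | 0.39 mM | 0.26 mM | 0.26 mM | 0.26 mM | 0.26 mM | 0.26 mM |
| temperature | 2 °C | 52 °C | 2 °C | 70 °C | 10 °C | 40 °C | −20 °C |
| remark | run made earlier | run made earlier | run made earlier |  |  |  |  |
| time |  |  |  | 3.0 h | 3.0 h | 3.0 h | 3.0 h |

- Wednesday's (time / h: monomer in chains / %, free monomer / %): 8.00: 0, 99.1; 15.0: 0, 96.6; 25.0: 0.3, 98.8; 40.0: 0, 99.5; 60.0: 0.8, 97.1; 120: 2.3, 97.1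
- Monday's (time / h: monomer in chains / %, free monomer / %): 0.667: 3.3, 95.7; 1.50: 8.0, 88.5; 3.00: 12.4, 79.6; 5.00: 18.6, 71.1; 8.00: 22.3, 63.5; 10.0: 26.2, 58.0
- Thursday's (time / h: monomer in chains / %, free monomer / %): 10.0: 0, 98.7; 25.0: 0, 100.9; 40.0: 0.4, 98.9; 72.0: 0, 97.3; 120: 0.9, 97.5

(scatter of a reading: 1 percentage point)

- a reading or a percentage of monomer in chains counts all its forms, free or not
- a reading of free monomer is of its free form alone

- the flask that comes out highest in amount of monomer in chains, in percent of the free monomer charged, or "all alike" when all lie within 1.5 percentage points (red / grey / violet / ochre / all alike)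
- monomer in chains at the end, in percent of the free monomer charged, red
- monomer in chains at the end, in percent of the free monomer charged, grey
- monomer in chains at the end, in percent of the free monomer charged, violet
- monomer in chains at the end, in percent of the free monomer charged, ochre

Two chemists read the runs. Both start from Monday's, whose free monomer falls at a pseudo-first-order rate of 0.0814 h⁻¹ early and 0.0453 h⁻¹ late. Both also take Monday's first chain reading as a start rate, which becomes 0.0404 h⁻¹ of the charge at this initiator charge under a square-root order. Against Wednesday's last chain reading, which is barely above the scatter, this gives an activation energy near 82.6 kJ mol⁻¹.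

The steady chemist multiplies. Red starts at 0.201 h⁻¹, so 3.0 h gives 60.2%.

The burn-out chemist objects that the rate itself decays. As a reading, the time in which the rate halves, the rate half-life, is 9.75 h on Monday's. That is my figure; the forecast reads a half-life near 8 h. Shortened by the same activation energy, which is my assumption, it becomes 1.96 h in red, a count of 1.53. Integrating the decaying rate, I get 37.2%.

The forecast, on the burn-out side, goes lower, because “initiator dies within hours and the side path and monomer depletion take their share”. It names red highest, with red 24% (13% to 36%), grey 0.15%, violet 3.5% and ochre 0%.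

The flasks give red 22.8%, grey 0.132%, violet 3.43% and ochre 0%, so red is highest, and all four lie inside the forecast's ranges. Red's 22.8% counts idle adduct in, and that adduct stands at 23.9% of the charge, two monomers each. The forecast for red would be wrong if a run fell below 13% or above 36%. Red left ten times as long gives 27.4%.

    initiator → 2 initiating radical (k = 1.04 h⁻¹, Ea = 105 kJ mol⁻¹)
    free monomer + initiating radical → growing radical + monomer in chains (k = 5.40 × 10⁵ M⁻¹ s⁻¹, Ea = 10.0 kJ mol⁻¹)
    free monomer + growing radical → monomer in chains + growing radical, rate k3*[growing radical]*[free monomer] (k = 1.35 × 10⁷ M⁻¹ h⁻¹, Ea = 33.0 kJ mol⁻¹)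
    2 growing radical → dead chain (k = 4.30 × 10⁸ M⁻¹ s⁻¹, Ea = 9.00 kJ mol⁻¹)
    free monomer + monomer in chains ⇌ idle adduct, settled at all times (K = 31.7 M⁻¹, ΔH = −23.0 kJ mol⁻¹)
    crystals ⇌ monomer in chains, rate k6*(cs6 - [monomer in chains]) while solid is left; crystals form when [monomer in chains] > cs6 (solubility = 32.0 mM, k = 3.71 h⁻¹)
    (constants at 70 °C)

The steady view's region is a count under one. Violet's count is 0.0954, 91% of its initiator remains, and its 3.43% stands near the steady 3.76%. Now take the same flask as ochre, read at 50 min. Its rate half-life reckons to 58000 h, a count of 1.44 × 10⁻⁵. That flask keeps >99.9% of its initiator and >99.9% of its free monomer, with 0% monomer in chains.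

The readings come from a simulation on assumed constants; noise was put on by code.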